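**Plan**

- Retrosynthesis: (i) exchange of O-protecting groups for the two acetates; (ii) C8–C15 (ring D), opened to a lactone with H on C8 and a phenyl acrylate arm on C13; (iii) C15–C16, back to an enol triflate; (iv) ring C, back to a benzene ring; (v) C10–C20 with the C7–O lactone bond (formaldehyde) and C10–C9 (ketone arylation); (vi) ring A, to a Diels–Alder pair.
- Feature used by the key step: C8 is the α-carbon of the C7 lactone and is bonded to the C15 ketone. C15's other neighbour C16 (bearing the C17 methylene) sits on C13, which is 1,3 to C8 across C14 in ring C. The lactone enolate can therefore reach an acrylate carbonyl on C13 in a 5-exo closure that delivers ring D, the quaternary C8 and the finished enone together.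
- Forward order: ring A (Diels–Alder) → aryl group on C10 → C20 and the lactone ring → C1 alcohol → ring C by arene hydrogenation → acrylate arm on C13 → ring D (bicyclo[3.2.1]octane) → acetates.
- Stereochemistry: C4/C5 from the E-enal and a chiral hydrogen-bond catalyst; C10 from formaldehyde attack anti to C6; C1 from hydride attack anti to the aryl group; C9 from cis-hydrogenation on the C1 face; C13 by equilibration; C8 from the tether.

Key step: step 13

Remark: locants C1–C20 are ent-kaurane locants (C7 lactone carbonyl, C15 ketone, C16=C17 methylene, C19 free CH2OH, C20 lactone CH2); the catalyst of step 2 is defined as the antipode that gives the (4S,5S) series.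

Step 1
Reactants: 1 (tert-butyldimethylsilyloxy)acetaldehyde; 2 2-(triphenylphosphoranylidene)propanal
Product: 3 (E)-4-[(tert-butyldimethylsilyl)oxy]-2-methylbut-2-enal
Conditions: PhMe, 90 °C
Reagents that add atoms: none
Why: Wittig olefination with the formyl-stabilized ylide should give the E-trisubstituted enal (CH3 cis to CH2OTBS), whose geometry later fixes the cis relationship of the C4 methyl and the C5 CH2O group.

Step 2
Reactants: 3 (E)-4-[(tert-butyldimethylsilyl)oxy]-2-methylbut-2-enal; 4 (E)-3-[(tert-butyldimethylsilyl)oxy]-N,N-dimethylbuta-1,3-dien-1-amine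
Product: 7 (4S,5S)-5-{[(tert-butyldimethylsilyl)oxy]methyl}-4-(hydroxymethyl)-4-methylcyclohex-2-en-1-one, via cycloadduct 5 (not isolated), via amino alcohol 6 (not isolated)
Conditions: 4 (1.5 equiv), 1-naphthyl-TADDOL (20 mol%, enantiomer chosen for the 4S,5S enone), PhMe, −40 °C; LiAlH4, Et2O, −78 °C; 0.1 M HCl, THF, 0 °C
Reagents that add atoms: none
Why: Diels–Alder reaction of the 1-amino-3-siloxydiene (its CH2 terminus C10 bonds to the enal β-carbon C5, its amino carbon C3 to C4) under hydrogen-bond activation of the aldehyde by the chiral diol should set C4 and C5 (relative configuration from the E-enal, absolute from the catalyst); hydride reduction of the formyl group, enol ether hydrolysis and β-elimination of dimethylamine then unveil the cyclohexenone, the brief cold dilute acid being expected to spare the primary TBS ether.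

Step 3
Reactants: 7 (4S,5S)-5-{[(tert-butyldimethylsilyl)oxy]methyl}-4-(hydroxymethyl)-4-methylcyclohex-2-en-1-one
Product: 8 (4S,5S)-5-{[(tert-butyldimethylsilyl)oxy]methyl}-4-[(methoxymethoxy)methyl]-4-methylcyclohex-2-en-1-one
Conditions: MOMCl, i-Pr2NEt, CH2Cl2, 0 °C to rt
Reagents that add atoms: chloromethyl methyl ether, COCCl
Why: O-alkylation of the neopentyl primary alcohol gives a MOM ether that should survive all later base, hydride, hydrogenation and fluoride steps and can be removed last without touching acetates.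

Step 4
Reactants: 8 (4S,5S)-5-{[(tert-butyldimethylsilyl)oxy]methyl}-4-[(methoxymethoxy)methyl]-4-methylcyclohex-2-en-1-one; 9 dimethyl 4-bromoisophthalate
Product: 10 C10-aryl enone (aryl on C10 trans to the C5 CH2OTBS group)
Conditions: Pd2(dba)3, XPhos, K3PO4, PhMe, 80 °C
Reagents that add atoms: none
Why: Palladium-catalysed ketone α-arylation; the enone has no γ-hydrogen (C4 is quaternary), so only the C10 enolate can form and couple, and the C10 configuration is irrelevant because this centre is enolized again in step 5.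

Step 5
Reactants: 10 C10-aryl enone
Product: 12 spiro lactone enone (ring A enone spiro-fused at C10 to the isochromanone; aryl carbon C9 cis to C6 and C20 trans to C6), via aldol adduct 11 (not isolated)
Conditions: 37% aq. HCHO, K2CO3, MeOH/THF, 0 °C to rt
Reagents that add atoms: formaldehyde, C=O
Why: Crossed aldol addition of the aryl-stabilized C10 enolate to formaldehyde should occur on the face opposite to the C5 CH2OTBS and C4 methyl groups, and the new C20 alkoxide closes the six-membered lactone onto the ortho ester (lactonization), which makes the addition irreversible and sets the quaternary C10.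

Step 6
Reactants: 12 spiro lactone enone
Product: 13 allylic alcohol (C1 hydroxyl cis to C9)
Conditions: NaBH4, CeCl3·7H2O, MeOH, −40 °C
Reagents that add atoms: none
Why: Luche reduction gives 1,2-reduction of the enone; hydride should approach C1 from the face that carries only C20 and C19, opposite to the aryl ring, C6 and the C4 methyl, which places the C1 hydroxyl cis to C9.

Step 7
Reactants: 13 allylic alcohol
Product: 14 hydroxy lactone ester (ring A saturated; ring C all-cis with H8 H9 H13 on the C1 face; cis-fused lactone)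
Conditions: H2 (60 bar), 5% Rh/Al2O3, i-PrOH, 40 °C
Reagents that add atoms: none
Why: Heterogeneous rhodium-catalysed arene hydrogenation adds all hydrogens to one face of the benzene ring and also saturates C2=C3; the arene should bind through its face on the C1 side, which carries the hydroxyl group, because the other face is screened by the axial C4 methyl or C6 group, and this sets C9.

Step 8
Reactants: 14 hydroxy lactone ester
Product: 15 C1 silyl ether of 14
Conditions: TBSOTf, 2,6-lutidine, CH2Cl2, −78 to 0 °C
Reagents that add atoms: tert-butyldimethylsilyl trifluoromethanesulfonate, CC(C)(C)[Si](C)(C)OS(=O)(=O)C(F)(F)F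
Why: Silylation of the hindered secondary alcohol with the silyl triflate protects O1 so that it cannot compete with O20 for the C7 carbonyl when the lactone is opened and reclosed in step 9.

Step 9
Reactants: 15 C1 silyl ether of 14
Product: 18 lactone acid (C13 carboxyl trans to C10; trans-fused lactone), via epimerized ester 16 (not isolated), via seco diacid 17 (not isolated)
Conditions: NaOMe, MeOH, 60 °C; LiOH, THF/H2O, 40 °C; 1 M HCl to pH 3; PPTS, PhMe, 60 °C
Reagents that add atoms: lithium hydroxide, [Li+].[OH-]
Why: Base-mediated epimerization places the C13 ester equatorial and therefore trans to the equatorial C10 substituent on C9 (thermodynamic control sets C13; C8 also equilibrates but is reset in step 13), saponification cleaves both esters, and acid-catalysed lactonization recloses only the six-membered C7/O20 lactone, leaving the C13 acid free.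

Step 10
Reactants: 18 lactone acid
Product: 20 C13 methyl ketone, via acid chloride 19 (not isolated)
Conditions: 1-chloro-N,N,2-trimethylprop-1-en-1-amine, CH2Cl2, 0 °C; Me2CuLi, Et2O, −78 °C
Reagents that add atoms: lithium dimethylcuprate, [Li+].C[Cu-]C
Why: Neutral acid chloride formation followed by organocuprate acylation stops at the methyl ketone and leaves the lactone untouched, and the C13 centre remains in its thermodynamically preferred equatorial configuration.

Step 11
Reactants: 20 C13 methyl ketone
Product: 21 enol triflate (C13 prop-1-en-2-yl trifluoromethanesulfonate)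
Conditions: KN(SiMe3)2, THF, −78 °C (ketone added to base); PhNTf2, −78 to 0 °C
Reagents that add atoms: N-phenylbis(trifluoromethanesulfonimide), O=S(=O)(N(c1ccccc1)S(=O)(=O)C(F)(F)F)C(F)(F)F
Why: Kinetic deprotonation of the ketone at its CH3 group (the ketone is far more acidic than the lactone) and O-triflation of the enolate give the 1,1-disubstituted enol triflate, after which C13 can no longer epimerize.

Step 12
Reactants: 21 enol triflate
Product: 22 phenyl acrylate (phenyl 2-(C13-yl)prop-2-enoate)
Conditions: Pd(OAc)2, Xantphos, CO (1 atm), PhOH, Et3N, DMF, 60 °C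
Reagents that add atoms: carbon monoxide, [C-]#[O+]; phenol, Oc1ccccc1
Why: Palladium-catalysed carbonylation of the enol triflate with phenol as nucleophile (aryloxycarbonylation) installs C15 as a phenyl ester, which is a good acyl donor and releases a weakly nucleophilic leaving group.

Step 13
Reactants: 22 phenyl acrylate
Product: 24 protected tetracycle (O1 and O6 TBS ethers; O19 MOM ether; ring D closed), via lithium enolate 23 (not isolated)
Conditions: LiN(SiMe3)2, THF, −78 to −30 °C; AcOH, −78 °C
Reagents that add atoms: none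
Why: Dieckmann (intramolecular Claisen) condensation: the amide base removes the only acidic proton, H8 (the C13 proton is cross-conjugated and not acidified), the lactone enolate carbon C8 adds to the acrylate carbonyl C15 and phenoxide is expelled. The closest known reaction type is the Dieckmann cyclization of an ester enolate onto an aryl ester to give an α-quaternary β-keto ester. Ring D closes 5-exo-trig and completes the bicyclo[3.2.1]octane; attack on the methylene carbon C17 would be 5-endo-trig and O-acylation would give a seven-membered ring, so both should be disfavoured. C8 is the only new stereocentre and is fixed by the tether: C15 can reach C8 only from the face of ring C that carries the C13 side chain, through a boat-like ring C with that chain pseudo-axial. The step needs acylation to outrun retro-Claisen opening and conjugate addition to the new enone, which the poorly nucleophilic lithium phenoxide and the cold acidic quench should secure.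

Step 14
Reactants: 24 protected tetracycle
Product: 25 1,6-diol (O19 MOM ether)
Conditions: HF·pyridine, pyridine, THF, 0 °C to rt
Reagents that add atoms: none
Why: Fluoride desilylation under buffered, mildly acidic conditions should remove both TBS ethers while the exo-methylene ketone, the β-keto lactone and the MOM ether are tolerated.

Step 15
Reactants: 25 1,6-diol (O19 MOM ether)
Product: 26 1,6-diacetate (O19 MOM ether)
Conditions: Ac2O, pyridine, DMAP (cat.), CH2Cl2, 0 °C to rt
Reagents that add atoms: acetic anhydride, CC(=O)OC(C)=O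
Why: DMAP-catalysed acetylation esterifies the primary C6 and the secondary C1 hydroxyl while O19 stays masked.

Step 16
Reactants: 26 1,6-diacetate (O19 MOM ether)
Product: 27 target CNP0370815.4
Conditions: Me2BBr, CH2Cl2, −78 °C; sat. aq. NaHCO3
Reagents that add atoms: none
Why: Boron halide cleavage of the MOM acetal at low temperature (bromide opens the boron-activated acetal and the bromomethyl ether hydrolyses on work-up) spares acetates, lactones and enones and releases the C19 hydroxyl.

**Compound list**

1 | (tert-butyldimethylsilyloxy)acetaldehyde | O=CCO[Si](C)(C)C(C)(C)C | starting material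
2 | 2-(triphenylphosphoranylidene)propanal | CC(C=O)=P(c1ccccc1)(c1ccccc1)c1ccccc1 | starting material
3 | (E)-4-[(tert-butyldimethylsilyl)oxy]-2-methylbut-2-enal | O=C/C(C)=C/CO[Si](C)(C)C(C)(C)C | intermediate
4 | (E)-3-[(tert-butyldimethylsilyl)oxy]-N,N-dimethylbuta-1,3-dien-1-amine | C=C(O[Si](C)(C)C(C)(C)C)/C=C/N(C)C | starting material
5 | cycloadduct: 2-(dimethylamino)-1-methyl-6-(TBSO-methyl)-4-(TBSO)cyclohex-3-ene-1-carbaldehyde (1-CH3 cis to 6-CH2OTBS; NMe2 cis to CHO) | O=C[C@@]1(C)[C@@H](N(C)C)C=C(O[Si](C)(C)C(C)(C)C)C[C@@H]1CO[Si](C)(C)C(C)(C)C | intermediate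
6 | amino alcohol: 1-(hydroxymethyl) analogue of 5 | OC[C@@]1(C)[C@@H](N(C)C)C=C(O[Si](C)(C)C(C)(C)C)C[C@@H]1CO[Si](C)(C)C(C)(C)C | intermediate
7 | (4S,5S)-5-{[(tert-butyldimethylsilyl)oxy]methyl}-4-(hydroxymethyl)-4-methylcyclohex-2-en-1-one (4-CH3 cis to 5-CH2OTBS) | O=C1C=C[C@](C)(CO)[C@@H](CO[Si](C)(C)C(C)(C)C)C1 | intermediate
8 | (4S,5S)-5-{[(tert-butyldimethylsilyl)oxy]methyl}-4-[(methoxymethoxy)methyl]-4-methylcyclohex-2-en-1-one | O=C1C=C[C@](C)(COCOC)[C@@H](CO[Si](C)(C)C(C)(C)C)C1 | intermediate
9 | dimethyl 4-bromoisophthalate | COC(=O)c1ccc(Br)c(C(=O)OC)c1 | starting material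
10 | C10-aryl enone: dimethyl 4-arylisophthalate with the ring A enone attached through C10, aryl trans to the C5 CH2OTBS group | O=C1C=C[C@](C)(COCOC)[C@@H](CO[Si](C)(C)C(C)(C)C)[C@@H]1c1ccc(C(=O)OC)cc1C(=O)OC | intermediate
11 | aldol adduct: C10-hydroxymethyl derivative of 10 (CH2OH trans to CH2OTBS) | O=C1C=C[C@](C)(COCOC)[C@@H](CO[Si](C)(C)C(C)(C)C)[C@@]1(CO)c1ccc(C(=O)OC)cc1C(=O)OC | intermediate
12 | spiro lactone enone: ring A enone spiro-fused at C10 to the isochromanone (C7 lactone, C13 methyl ester on the arene); C9 cis to C6, C20 trans to C6 | O=C1C=C[C@](C)(COCOC)[C@@H](CO[Si](C)(C)C(C)(C)C)[C@]12COC(=O)c1cc(C(=O)OC)ccc12 | intermediate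
13 | allylic alcohol: C1 hydroxyl cis to C9 | O[C@H]1C=C[C@](C)(COCOC)[C@@H](CO[Si](C)(C)C(C)(C)C)[C@]12COC(=O)c1cc(C(=O)OC)ccc12 | intermediate
14 | hydroxy lactone ester: ring A saturated, ring C all-cis cyclohexane (H8, H9, H13 cis), cis-fused lactone, C13 CO2Me cis to C10 | COC(=O)[C@H]1CC[C@H]2[C@@]3(COC(=O)[C@H]2C1)[C@@H](O)CC[C@](C)(COCOC)[C@H]3CO[Si](C)(C)C(C)(C)C | intermediate
15 | C1 silyl ether of 14 | COC(=O)[C@H]1CC[C@H]2[C@@]3(COC(=O)[C@H]2C1)[C@@H](O[Si](C)(C)C(C)(C)C)CC[C@](C)(COCOC)[C@H]3CO[Si](C)(C)C(C)(C)C | intermediate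
16 | epimerized ester: C13 CO2Me trans to C10, trans-fused lactone | COC(=O)[C@@H]1CC[C@H]2[C@@]3(COC(=O)[C@@H]2C1)[C@@H](O[Si](C)(C)C(C)(C)C)CC[C@](C)(COCOC)[C@H]3CO[Si](C)(C)C(C)(C)C | intermediate
17 | seco diacid: free C20 hydroxyl, C7 and C16 carboxylic acids | OC(=O)[C@@H]1CC[C@H]([C@@H](C1)C(O)=O)[C@@]2(CO)[C@@H](O[Si](C)(C)C(C)(C)C)CC[C@](C)(COCOC)[C@H]2CO[Si](C)(C)C(C)(C)C | intermediate
18 | lactone acid: C13 carboxyl trans to C10, trans-fused lactone | OC(=O)[C@@H]1CC[C@H]2[C@@]3(COC(=O)[C@@H]2C1)[C@@H](O[Si](C)(C)C(C)(C)C)CC[C@](C)(COCOC)[C@H]3CO[Si](C)(C)C(C)(C)C | intermediate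
19 | acid chloride of 18 | ClC(=O)[C@@H]1CC[C@H]2[C@@]3(COC(=O)[C@@H]2C1)[C@@H](O[Si](C)(C)C(C)(C)C)CC[C@](C)(COCOC)[C@H]3CO[Si](C)(C)C(C)(C)C | intermediate
20 | C13 methyl ketone | CC(=O)[C@@H]1CC[C@H]2[C@@]3(COC(=O)[C@@H]2C1)[C@@H](O[Si](C)(C)C(C)(C)C)CC[C@](C)(COCOC)[C@H]3CO[Si](C)(C)C(C)(C)C | intermediate
21 | enol triflate: C13 prop-1-en-2-yl trifluoromethanesulfonate | C=C(OS(=O)(=O)C(F)(F)F)[C@@H]1CC[C@H]2[C@@]3(COC(=O)[C@@H]2C1)[C@@H](O[Si](C)(C)C(C)(C)C)CC[C@](C)(COCOC)[C@H]3CO[Si](C)(C)C(C)(C)C | intermediate
22 | phenyl acrylate: phenyl 2-(C13-yl)prop-2-enoate | C=C(C(=O)Oc1ccccc1)[C@@H]1CC[C@H]2[C@@]3(COC(=O)[C@@H]2C1)[C@@H](O[Si](C)(C)C(C)(C)C)CC[C@](C)(COCOC)[C@H]3CO[Si](C)(C)C(C)(C)C | intermediate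
23 | lithium enolate of the lactone of 22 (C7=C8) | C=C(C(=O)Oc1ccccc1)[C@@H]1CC[C@H]2[C@@]3(COC([O-])=C2C1)[C@@H](O[Si](C)(C)C(C)(C)C)CC[C@](C)(COCOC)[C@H]3CO[Si](C)(C)C(C)(C)C.[Li+] | intermediate
24 | protected tetracycle: O1 and O6 TBS ethers, O19 MOM ether, ring D closed | C=C1C(=O)[C@]23C[C@H]1CC[C@H]2[C@@]1(COC3=O)[C@@H](O[Si](C)(C)C(C)(C)C)CC[C@](C)(COCOC)[C@H]1CO[Si](C)(C)C(C)(C)C | intermediate
25 | 1,6-diol, O19 MOM ether | C=C1C(=O)[C@]23C[C@H]1CC[C@H]2[C@@]1(COC3=O)[C@@H](O)CC[C@](C)(COCOC)[C@H]1CO | intermediate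
26 | 1,6-diacetate, O19 MOM ether | C=C1C(=O)[C@]23C[C@H]1CC[C@H]2[C@@]1(COC3=O)[C@@H](OC(C)=O)CC[C@](C)(COCOC)[C@H]1COC(C)=O | intermediate
27 | CNP0370815.4 (1,6-diacetoxy-19-hydroxy-15-oxo-6,7-seco-kaur-16-en-7,20-olide with the configuration of the given SMILES) | C=C1C(=O)[C@]23C[C@H]1CC[C@H]2[C@@]1(COC3=O)[C@@H](OC(C)=O)CC[C@](C)(CO)[C@H]1COC(C)=O | target

**Step count and risks**

Total steps: 16. Longest linear sequence: 16 steps (1 to 27).

Steps most likely to fail:

Step 13. The amide base may attack the phenyl ester or add to the acrylate faster than it removes the hindered H8, and phenoxide may reopen the strained β-keto lactone by a retro-Claisen process on warming. The fallback sets out from 21 and comes back at 24; it replaces the acyl donor by an aldehyde, which has no leaving group. Palladium-catalysed formylation of 21 (Pd(OAc)2, dppp, CO, Et3SiH, Et3N, DMF, 70 °C) should give the 2-substituted acrolein F1. LiN(SiMe3)2 (THF, −78 °C) then closes ring D by intramolecular aldol addition of the lactone enolate to the aldehyde, giving the 15-hydroxy compound F2. Oxidation of this allylic alcohol (DMP, NaHCO3, CH2Cl2) gives 24.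

Step 7. Hydrogen may be delivered to the wrong face of the arene (poor facial selectivity), or saturation may stop part-way. The fallback sets out from 8 and comes back at 18; ring C is brought in partly saturated and C9 is set by a hydroxyl-directed homogeneous hydrogenation. Commercial dimethyl 4-oxocyclohexane-1,3-dicarboxylate is converted into the enol triflate F3 (NaH, PhNTf2, THF). Palladium-catalysed α-alkenylation of 8 with F3 (Pd2(dba)3, XPhos, K3PO4, PhMe) gives the alkenyl ketone F4. Formaldehyde and K2CO3 as in step 5 give the unsaturated spiro lactone F5 (C8=C9), and Luche reduction gives the allylic alcohol F6. Deprotonation at C11 with excess LiN(iPr)2 and kinetic α-protonation (AcOH, −78 °C) give the β,γ-unsaturated lactone F7 (C9=C11). Hydrogenation with [Ir(cod)(PCy3)(py)]PF6 (H2, CH2Cl2), directed by the homoallylic C1 hydroxyl, should add H9 on the C1 face and also reduce C2=C3. This gives the epimer mixture F8, which is 14 as a mixture at the enolizable centres C8 and C13; steps 8 and 9 converge it on 18.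

Step 4. Coupling at the hindered C10 position may be slow, and the product enolate may cyclize onto the ortho ester (enol lactone formation) during the coupling. The fallback sets out from 8 and comes back at 10; it is a metal-free arylation. Commercial dimethyl 4-iodoisophthalate is oxidised (mCPBA, TsOH·H2O, MeCN) in the presence of 1,3,5-trimethoxybenzene to the iodonium tosylate F9. The lithium enolate of 8 (LiN(SiMe3)2, THF, −78 °C) is then arylated by F9, which should transfer its electron-poor aryl group, to give 10.

**Further compounds**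

F1 | step 13 | 2-substituted acrolein (formyl analogue of 22) | C=C(C=O)[C@@H]1CC[C@H]2[C@@]3(COC(=O)[C@@H]2C1)[C@@H](O[Si](C)(C)C(C)(C)C)CC[C@](C)(COCOC)[C@H]3CO[Si](C)(C)C(C)(C)C
F2 | step 13 | 15-hydroxy compound (C15 carbinol of 24, C15 configuration open) | C=C1C(O)[C@]23C[C@H]1CC[C@H]2[C@@]1(COC3=O)[C@@H](O[Si](C)(C)C(C)(C)C)CC[C@](C)(COCOC)[C@H]1CO[Si](C)(C)C(C)(C)C
F3 | step 7 | dimethyl 4-{[(trifluoromethyl)sulfonyl]oxy}cyclohex-3-ene-1,3-dicarboxylate | COC(=O)C1CCC(OS(=O)(=O)C(F)(F)F)=C(C(=O)OC)C1
F4 | step 7 | C10-alkenyl enone | O=C1C=C[C@](C)(COCOC)[C@@H](CO[Si](C)(C)C(C)(C)C)C1C1=C(C(=O)OC)CC(CC1)C(=O)OC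
F5 | step 7 | unsaturated spiro lactone enone (C8=C9) | O=C1C=C[C@](C)(COCOC)[C@@H](CO[Si](C)(C)C(C)(C)C)[C@]12COC(=O)C3=C2CCC(C3)C(=O)OC
F6 | step 7 | allylic alcohol of F5 (C1 hydroxyl cis to C9) | O[C@H]1C=C[C@](C)(COCOC)[C@@H](CO[Si](C)(C)C(C)(C)C)[C@]12COC(=O)C3=C2CCC(C3)C(=O)OC
F7 | step 7 | β,γ-unsaturated lactone (C9=C11) | O[C@H]1C=C[C@](C)(COCOC)[C@@H](CO[Si](C)(C)C(C)(C)C)[C@]12COC(=O)C3C2=CCC(C3)C(=O)OC
F8 | step 7 | 14 as a mixture of epimers at C8 and C13 | COC(=O)C1CC[C@H]2[C@@]3(COC(=O)C2C1)[C@@H](O)CC[C@](C)(COCOC)[C@H]3CO[Si](C)(C)C(C)(C)C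
F9 | step 4 | [2,4-bis(methoxycarbonyl)phenyl](2,4,6-trimethoxyphenyl)iodonium 4-methylbenzenesulfonate | COC(=O)c1ccc([I+]c2c(OC)cc(OC)cc2OC)c(C(=O)OC)c1.Cc1ccc(cc1)S(=O)(=O)[O-]
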